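The benzene ring of the target carries all its functionality (C1 methyl ester, C2 OH, C4 OMe), whereas the C6 icosyl chain is an unbroken polymethylene run. The route therefore cuts the primary–primary CH2–CH2 bond between chain carbons C6' and C7' (counted from the ring). A copper-catalysed sp3–sp3 coupling of a tetradecyl Grignard reagent with an ω-bromohexyl arene completes the whole skeleton and the target in one operation; the free C2 phenol, as its magnesium phenoxide, chelates and masks the neighbouring ester, so no protecting group is needed. The precursor, methyl 2-(6-bromohexyl)-6-hydroxy-4-methoxybenzoate, comes in one step from the dianion of sparassol and 1,5-dibromopentane.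

Key step: step 2

Assumption: methyl 2-hydroxy-4-methoxy-6-methylbenzoate (sparassol) and tetradecylmagnesium chloride (1.0 M in THF) are taken as catalogue items.

Step 1
Reactants: 1 methyl 2-hydroxy-4-methoxy-6-methylbenzoate (sparassol); 2 1,5-dibromopentane
Product: 4 methyl 2-(6-bromohexyl)-6-hydroxy-4-methoxybenzoate, via dilithio dianion 3 (not isolated)
Conditions: LDA (commercial solution, 2.2 equiv), THF, −78 °C; cannulated into 2 (5 equiv) in THF, −78 → 0 °C; 1 M HCl
Reagents that add atoms: none
Why: LDA removes the phenolic proton and then a proton of the C6 methyl group (lateral lithiation of an o-toluate), and the soft benzylic carbanion of the resulting phenoxide/dienolate dianion should displace one bromide of the excess dibromide by SN2, while the lithium phenoxide deactivates the ester towards self-condensation and inverse addition suppresses reaction at the second C–Br terminus.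

Step 2
Reactants: 4 methyl 2-(6-bromohexyl)-6-hydroxy-4-methoxybenzoate; 5 tetradecylmagnesium chloride
Product: 8 methyl 2-hydroxy-6-icosyl-4-methoxybenzoate, via bromohexyl chloromagnesium phenoxide 6 (not isolated), via icosyl chloromagnesium phenoxide 7 (not isolated)
Conditions: 5 (2.4 equiv, slow addition), Li2CuCl4 (5 mol %), THF/NMP, −20 → 0 °C; 1 M HCl
Reagents that add atoms: none
Why: The first equivalent of 5 deprotonates the C2 phenol to the chloromagnesium phenoxide 6, whose six-membered chelate with the ester carbonyl, together with the two ortho substituents, makes the methyl ester a poor electrophile; Li2CuCl4 is reduced and transmetallated by further 5 to a tetradecylcuprate that attacks the primary C–Br carbon by SN2-type oxidative addition and then reductively eliminates from copper(III), forming the CH2–CH2 bond and returning copper(I) to the cycle. The closest known reaction type is the copper-catalysed cross-coupling of a Grignard reagent with a primary alkyl halide (Kochi–Tamura coupling with Li2CuCl4, in its NMP-accelerated form). No ring is closed and no stereocentre is formed. The selectivity required is chemoselectivity for substitution at C–Br over 1,2-addition to the ester and over homocoupling or elimination; it should be secured by the fast catalytic cuprate pathway at −20 to 0 °C, by slow addition of 5 and by the in-flask phenoxide masking of the salicylate. Acidic work-up protonates 7 to the target.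

Compound list
1 | methyl 2-hydroxy-4-methoxy-6-methylbenzoate (sparassol) | COC(=O)c1c(C)cc(OC)cc1O | starting material
2 | 1,5-dibromopentane | BrCCCCCBr | starting material
3 | dilithio dianion of 1 (lithium phenoxide, benzylic lithium) | COC(=O)c1c(C[Li])cc(OC)cc1O[Li] | intermediate
4 | methyl 2-(6-bromohexyl)-6-hydroxy-4-methoxybenzoate | COC(=O)c1c(CCCCCCBr)cc(OC)cc1O | intermediate
5 | tetradecylmagnesium chloride | CCCCCCCCCCCCCC[Mg]Cl | starting material
6 | chloromagnesium phenoxide of 4 | COC(=O)c1c(CCCCCCBr)cc(OC)cc1O[Mg]Cl | intermediate
7 | chloromagnesium phenoxide of 8 | CCCCCCCCCCCCCCCCCCCCc1cc(OC)cc(O[Mg]Cl)c1C(=O)OC | intermediate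
8 | methyl 2-hydroxy-6-icosyl-4-methoxybenzoate | CCCCCCCCCCCCCCCCCCCCc1cc(OC)cc(O)c1C(=O)OC | target

Total step count: 2
Longest linear sequence: 2 steps

Steps most likely to fail (the route has two steps, so both are given, the more exposed first)

Step 1. The dianion may react at both ends of the dibromide, or the product may be deprotonated again at the benzylic position by unreacted dianion and then cyclise onto, or be alkylated a second time by, the remaining C–Br terminus. Fallback with a monofunctional electrophile: it sets out from 1, whose dianion 3 is generated as before and alkylated with tert-butyl(5-bromopentyloxy)dimethylsilane (THF, −78 → 0 °C) to give methyl 2-[6-(tert-butyldimethylsilyloxy)hexyl]-6-hydroxy-4-methoxybenzoate F1. Desilylation with aqueous HF in MeCN should give methyl 2-hydroxy-6-(6-hydroxyhexyl)-4-methoxybenzoate F2, and an Appel bromination (CBr4, PPh3, CH2Cl2, 0 °C) of the primary alcohol brings the route back at 4.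

Step 2. The Grignard reagent may add to the ester faster than the copper cycle turns over, or the bromide may be consumed by elimination and homocoupling. Fallback with a non-basic nucleophile and a palladium cycle: it sets out from 4. 1-Tetradecene is hydroborated with 9-BBN-H (THF, 0 °C → rt) to give 9-tetradecyl-9-borabicyclo[3.3.1]nonane F3, which is coupled with 4 in an alkyl–alkyl Suzuki–Miyaura reaction (Pd(OAc)2, PCy3, K3PO4·H2O, THF, rt, with extra base for the phenol). This forms the same CH2–CH2 bond and comes back at 8.

Further compounds
F1 | step 1 | methyl 2-[6-(tert-butyldimethylsilyloxy)hexyl]-6-hydroxy-4-methoxybenzoate | COC(=O)c1c(CCCCCCO[Si](C)(C)C(C)(C)C)cc(OC)cc1O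
F2 | step 1 | methyl 2-hydroxy-6-(6-hydroxyhexyl)-4-methoxybenzoate | COC(=O)c1c(CCCCCCO)cc(OC)cc1O
F3 | step 2 | 9-tetradecyl-9-borabicyclo[3.3.1]nonane | CCCCCCCCCCCCCCB1C2CCCC1CCC2
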